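At early times the eta run gives a straight line, and I reckon the five flasks from that line.

| flask | starting material | partner | free catalyst | temperature | remark | time |
|---|---|---|---|---|---|---|
| eta | 0.28 M | 0.25 M | 0.25 mM | 25 °C | run made earlier |  |
| oak | 0.12 M | 0.0800 M | 0.50 mM | 25 °C |  | 40 h |
| larch | 0.25 M | 0.250 M | 0.25 mM | 25 °C |  | 40 h |
| elm | 0.50 M | 0.250 M | 0.25 mM | −5 °C |  | 40 h |
| alder | 0.25 M | 0.800 M | 0.15 mM | 25 °C |  | 40 h |
| ash | 0.50 M | 0.500 M | 0.25 mM | 45 °C |  | 40 h |

eta run (percent of the starting material charged)

| time / h | product / % |
|---|---|
| 1.33 | 2.3 |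
| 2.50 | 4.9 |
| 4.00 | 7.3 |
| 5.00 | 9.5 |
| 6.00 | 10.8 |
| 8.00 | 14.4 |

(each reading ± 0.3 percentage points)

* ranking by amount of product, in percent of the starting material charged, from high to low, at 40 h (oak / larch / elm / alder / ash)
* the amount of product, in percent of the starting material charged of the flask you put first, at 40 h
* the amount of product, in percent of the starting material charged of the flask you put last, at 40 h

- the earlier runs do not show what temperature does; that part of a forecast is a guess
- no earlier run changes the charge of free catalyst; that part of a forecast is a guess

Between its first and last readings the eta run makes product at a steady rate, with no visible slowing by 14.4 %. I therefore treat the rate as zero-order in both reagents and as proportional to the catalyst charged, which is my assumption.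

rate = 0.00508 M/h

Dividing by the catalyst gives the turnover frequency, the product made per hour per unit of catalyst charged:

20.3 /h

Dividing the smaller charge of each flask by turnover frequency times catalyst gives a ladder of exhaustion times at 25 °C:

oak: 7.87 h

larch: 49.2 h

alder: 82.0 h

ash: 98.4 h

The reckoned time of oak is shorter than 40 h, and oak holds less partner than starting material, so partner is its limiting reagent and I cap oak at 66.7 %. The reckoned time of larch is longer than 40 h, so I reckon larch at 81.3 %, and in the same way alder at 48.8 %.

Equal charges make larch the zero of the scale for ash. Ash carries twice the starting material on the same charge of catalyst, so the rate of the eta run brings it to 40.6 % in this reckoning, and I guess that warming to 45 °C lifts ash above larch. Elm reckons to the same 40.6 % at that rate, less than alder, and I guess that cooling to −5 °C lowers it further. My order is ash, larch, oak, alder, elm.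

The forecast gives ash > larch > oak > alder > elm, with 96 % (82 % to 100 %) and 3.5 % (1.8 % to 7 %), and says of ash that “the rate rises about fourfold”.

The flasks give ash > larch > oak > alder > elm, with ash at 91.5 % and elm at 1.33 %.

    starting material + free catalyst → catalyst intermediate A (k = 1400 /M/h, Ea = 46.0 kJ/mol)
    partner + catalyst intermediate A → catalyst intermediate B (k = 3300 /M/h, Ea = 55.0 kJ/mol)
    catalyst intermediate B ⇌ by-product + catalyst intermediate C (K = 6.20 M, k = 65.0 /h, Ea = 75.0 kJ/mol, ΔH = −24.0 kJ/mol)
    catalyst intermediate C ⇌ catalyst intermediate D (K = 0.760, k = 2000 /h, Ea = 77.0 kJ/mol, ΔH = 5.00 kJ/mol)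
    catalyst intermediate D → free catalyst + product (k = 82.0 /h, Ea = 76.0 kJ/mol)
    free catalyst → spent catalyst A (k = 6.80 × 10⁻⁵ /h, Ea = 109 kJ/mol)
    free catalyst → spent catalyst B (k = 0.0460 /h, Ea = 90.0 kJ/mol)
    (constants at 25 °C)

At 40.0 h, spent catalyst B holds 98.7 % of the catalyst in ash. Left until 400 h, ash gives 91.7 % of product. Now take the neighbour of ash with 0.12 M of partner. The turnover frequency of the eta run reckons the catalyst of this neighbour to 0.203 M of product in 40 h, more than its partner, so the reckoning caps this neighbour at 24.0 %. The neighbour gives 24.0 %.

The runs stem from a simulated flask for an exercise; noise was put on by code.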